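**Remarks on the chemistry (assumptions)**

- Locants: hydrindanes are numbered as 1H-indene (C1 acetyl carbon, C2, C3, C3a, C4 methylidene carbon, C5, C6, C7 isopropyl carbon, C7a). Decalins 18–24 are numbered so that C1, C2 and C3 later become hydrindane C1, the acetyl carbonyl carbon and hydrindane C2; C5 bears the methylidene, C7 the silyloxy and C8 the isopropyl group. The α face is the face of H-7a (H-8a).
- In 23 the C1–O bond is α and equatorial, and 25 carries the acetyl group α at C1. This is the relation that inversion at C1 demands, so the precursor and the product of the key step are used as drawn.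
- Vinylmagnesium bromide, isopropenylmagnesium bromide (the Grignard reagent of 2-bromopropene) and 3-[(tert-butyldimethylsilyl)oxy]propanal are taken as purchasable.

## Structural features

Compound 35 is a trans-fused hydrindane: cyclohexane ring A (C3a, C4, C5, C6, C7, C7a) and cyclopentane ring B (C1, C2, C3, C3a, C7a) share the C3a–C7a bond, with H-3a and H-7a on opposite faces. Ring A carries an exocyclic methylidene at C4, an axial acyloxy group at C6 and an equatorial isopropyl group at C7, cis to each other. Ring B carries an acetyl group at C1 and an angelate at C2, cis to each other and on the face of H-7a. Five stereocentres are contiguous (C6, C7, C7a, C1, C2), C3a adjoins C7a, and two more sit in the (2S,3S)-epoxyangelate on O-6. The fragile groups are the β-acyloxy ketone (acidic H-1, so loss of angelate or epimerisation), the angelate (Z to E drift to tiglate), the epoxide, and the exocyclic alkene (migration into the ring). The real difficulty is the strained trans-hydrindane whose five-membered ring bears the cis acetyl/acyloxy pair next to the ring fusion, together with the placing of two different hindered esters. The key step exploits the C1–C(=O)CH3 unit beside oxygenated C2: the acetyl carbonyl carbon is read as a methyl-bearing ring carbon of a cadinane-type decalin that has been extruded from the six-membered ring.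

## Logic of the disconnections

- **35 ⇒ 30 + 33.** The C6 O–acyl bond is cut last, because the epoxy ester is the most sensitive group. This leaves a mono-ester alcohol and a small chiral acid. The forward step must acylate a hindered axial alcohol without disturbing the β-acyloxy ketone.
- **30 ⇒ 29 ⇒ 26 + 27.** The C2 O–acyl bond is cut next, after exchanging the C6 ester for a robust silyl ether. Two silyl groups of different lability let the two hydroxyls be unmasked in order. The forward acylation must keep the Z geometry of the acid.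
- **26 ⇒ 25 ⇒ 23.** The C1–C2 bond of ring B is cut and C2 is reconnected to the acetyl carbonyl carbon. This turns the trans-hydrindane into an easier trans-decalin and postpones the β-oxy ketone to a late stage. The forward 1,2-shift needs an α-equatorial leaving group at C1 and a free tertiary hydroxyl beside it.
- **23 ⇒ 22 ⇒ 21 ⇒ 19.** The sulfonate, the triethylsilyl group and the two hydroxyls at C1 and C2 are removed, leaving a trisubstituted alkene beside an allylic alcohol. Three stereocentres become one. The forward dihydroxylation must occur syn to the allylic hydroxyl and must spare the exocyclic alkene.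
- **19 ⇒ 18 ⇒ 17.** The C3 carbinol goes back to the enone, and the C1=C2 alkene of ring B is cut by retro-metathesis. This gives a monocyclic triene. The forward ring closure must join the vinyl group and the isopropenyl ketone, not the 1,1-disubstituted ring methylidene.
- **17 ⇒ 16 ⇒ 15 ⇒ 14.** The acyl–isopropenyl bond is cut back to an ester by way of the N-methoxy-N-methylamide, and the exocyclic C=C goes back to the ring ketone. The ketone is methylenated first so that it never meets the Grignard reagents.
- **14 ⇒ 11 + 12.** The C7a–vinyl bond and the C3a–CH2 bond are cut together, which leaves a 4,5-disubstituted cyclohexenone, a vinyl metal and an alkylating agent. The forward step must add anti to the isopropyl group and then alkylate anti to the new vinyl group.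
- **11 ⇒ 10 ⇒ 9 ⇒ 8.** The ring A alkene is cut by retro-metathesis and the vinyl–carbinol bond is cut to an aldehyde. The carbinol configuration is irrelevant because it is oxidised.
- **8 ⇒ 7 ⇒ 6 ⇒ 5 ⇒ 3 + 4, and 3 ⇒ 2 ⇒ 1.** The C6–C7 bond is cut by retro-allylboration. Both ring A stereocentres arise in one step, so the forward reaction needs an E allylboronate (anti pair) and a chiral catalyst (absolute sense).
- **33 ⇒ 32 ⇒ 31 ⇒ 27.** The epoxy acid is traced to the allylic alcohol of the same Z acid that supplies the angelate. The forward epoxidation sets both epoxide centres.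

## Other disconnections considered

**Alternative 1:** The cut is at C1–C7a and C3–C3a, which takes ring B apart into the acyclic E-enone A1 and the ynone A2.
- *Forward key step:* a chiral nucleophilic phosphine adds to A2 and isomerises it to a 1,3-dipole. The acyl-bearing carbon attacks C7a of A1, the C3a enolate closes onto the far dipole carbon, and loss of the phosphine gives cyclopentene A3.
- *In favour:* two C–C bonds and ring B form in one catalytic, convergent step. The trans relation at C3a/C7a follows from the E alkene.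
- *Against here:* the dipole must choose between its two termini on a β-branched, slow aliphatic enone, and the catalyst must match or override the neighbouring C7 centre. After the annulation C1 and C2 are still sp2, so the cis acetyl/oxygen pair has to come from a reversible oxa-conjugate addition with protonation control at C1. Ring A must then be closed by an aldol in a molecule with two methyl ketones, and the C4 methylenation must tell the same two ketones apart.
- *Comparison:* on structure, A3 holds almost the whole carbon skeleton earlier than any compound of the chosen route; on convergence and on steps to the skeleton this alternative is the better one. On mechanism, a stepwise ionic annulation under catalyst control stands against a stereospecific 1,2-shift under substrate control, which fixes C1 by inversion with C2 already in place. On step economy overall, the steps saved early would probably be spent again on C1, C2, C6 and on ketone differentiation.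

**Alternative 2:** The cut is at C2–C3.
- *Forward key step:* in the siloxycyclopropane aldehyde A4 a zinc or titanium Lewis acid opens the three-membered ring at the C3–C4 bond. The resulting C3 homoenolate of the C4 ketone adds to the tethered aldehyde (5-exo-trig), which gives carbinol A5.
- *In favour:* the ring and the C2 carbinol form together, the trans fusion is already present, and no migratory aptitude is involved. The acetyl group stays masked as a ketal, so no β-oxy ketone is exposed during ring formation; on this point the alternative is better than the chosen plan. The C4 ketone also emerges free for a late methylenation with no second alkene in the molecule.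
- *Against here:* A4 needs an epimerisable C1 centre α to an aldehyde. It needs a regioselective and face-selective cyclopropanation of a ring A silyl enol ether. The aldehyde addition must give the α carbinol. Zinc homoenolates add sluggishly to aldehydes, and titanium conditions threaten the ketal and the silyl ether.
- *Comparison:* on structure, the chosen plan carries C1 as a configurationally fixed ring carbinol until the shift, while this plan carries it as a labile side-chain centre. On mechanism, a polar addition whose C2 outcome depends on chelation stands against a shift whose C1 outcome is dictated by geometry. On step economy, the count is expected to be similar or somewhat longer because of the separate build-up of the C1 side chain and the cyclopropane.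

**Alternative 3:** The cut is again a six-to-five contraction, but through the diazoketone A6.
- *Forward key step:* irradiation expels nitrogen while C7a shifts from the carbonyl carbon to the diazo carbon. The ketene is trapped by N,O-dimethylhydroxylamine to give Weinreb amide A7, and methyl addition would later give the acetyl group.
- *In favour:* photochemical contraction of cyclic diazoketones is dependable. The migrating C7a is an ordinary secondary carbon that moves with retention, so the trans fusion passes on exactly as in the chosen plan; on this point the two are equal. No hindered sulfonate is needed and no oxygenated carbon has to migrate; on this point the alternative is better.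
- *Against here:* C1 is set by protonation after ketene capture and not by a stereospecific event, and the required cis arrangement with the C2 silyloxy group is probably the less stable one. Diazo transfer must go through an enolate that has a β-silyloxy leaving group. The carbene has a competing 1,2-hydride shift from oxygenated C2. Amide-to-ketone conversion, ketal removal and methylenation still follow.
- *Comparison:* on structure, both plans use the same cadinane-type decalin. On mechanism, the chosen shift creates C1 by inversion, while this one leaves C1 to kinetic protonation. On step economy, the chosen plan reaches the acetyl group directly, while this one needs about three more operations after the contraction.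

Key step: step 19

## Route

Step 1
Reactants: 1 (2E)-4-methylpent-2-enal
Product: 2 (2E)-4-methylpent-2-en-1-ol
Conditions: NaBH4, CeCl3·7H2O, MeOH, 0 °C
Reagents that add atoms: none
Why: Luche reduction; the cerium-activated carbonyl takes hydride 1,2, so the E alkene should stay untouched; no stereocentre is formed.

Step 2
Reactants: 2 (2E)-4-methylpent-2-en-1-ol
Product: 3 2-[(2E)-4-methylpent-2-en-1-yl]-4,4,5,5-tetramethyl-1,3,2-dioxaborolane
Conditions: B2pin2, [Pd(MeCN)4](BF4)2 (5 mol %), DMSO/MeOH, 40 °C
Reagents that add atoms: bis(pinacolato)diboron, CC1(C)OB(OC1(C)C)B1OC(C)(C)C(C)(C)O1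
Why: palladium-catalysed borylation of an allylic alcohol (C–O to C–B exchange through a π-allyl complex of divalent palladium); boron should go to the unsubstituted terminus and the more stable E geometry should be kept.

Step 3
Reactants: 3 2-[(2E)-4-methylpent-2-en-1-yl]-4,4,5,5-tetramethyl-1,3,2-dioxaborolane; 4 3-[(tert-butyldimethylsilyl)oxy]propanal
Product: 5 (3R,4S)-1-[(tert-butyldimethylsilyl)oxy]-4-(propan-2-yl)hex-5-en-3-ol
Conditions: (S)-TRIP [(S)-3,3′-bis(2,4,6-triisopropylphenyl)-1,1′-binaphthyl-2,2′-diyl hydrogen phosphate] (5 mol %), 4 Å MS, toluene, −30 → 0 °C; aqueous work-up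
Reagents that add atoms: none
Why: chiral phosphoric acid-catalysed allylboration through a closed chair transition state; the E boronate gives the anti pair, and the S acid (mirror image of the acid known to send allyl groups to the Re face) should direct attack to the Si face, giving 3R and hence 4S.

Step 4
Reactants: 5 (3R,4S)-1-[(tert-butyldimethylsilyl)oxy]-4-(propan-2-yl)hex-5-en-3-ol
Product: 6 (3R,4S)-1,3-bis[(tert-butyldimethylsilyl)oxy]-4-(propan-2-yl)hex-5-ene
Conditions: TBSOTf, 2,6-lutidine, CH2Cl2, −78 → 0 °C
Reagents that add atoms: tert-butyldimethylsilyl trifluoromethanesulfonate, CC(C)(C)[Si](C)(C)OS(=O)(=O)C(F)(F)F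
Why: silyl ether formation; the silyl triflate is reactive enough for the hindered secondary alcohol beside the isopropyl-bearing carbon.

Step 5
Reactants: 6 (3R,4S)-1,3-bis[(tert-butyldimethylsilyl)oxy]-4-(propan-2-yl)hex-5-ene
Product: 7 (3R,4S)-3-[(tert-butyldimethylsilyl)oxy]-4-(propan-2-yl)hex-5-en-1-ol
Conditions: HF·pyridine, pyridine, THF, 0 °C
Reagents that add atoms: none
Why: selective desilylation; the unhindered primary silyl ether should be cleaved much faster than the secondary one flanked by the isopropyl-bearing carbon.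

Step 6
Reactants: 7 (3R,4S)-3-[(tert-butyldimethylsilyl)oxy]-4-(propan-2-yl)hex-5-en-1-ol
Product: 8 (3R,4S)-3-[(tert-butyldimethylsilyl)oxy]-4-(propan-2-yl)hex-5-enal
Conditions: Dess–Martin periodinane, CH2Cl2, 0 °C → rt
Reagents that add atoms: none
Why: Dess–Martin oxidation; non-basic conditions should avoid β-elimination of the silyloxy group from the new aldehyde.

Step 7
Reactants: 8 (3R,4S)-3-[(tert-butyldimethylsilyl)oxy]-4-(propan-2-yl)hex-5-enal
Product: 9 (5R,6S)-5-[(tert-butyldimethylsilyl)oxy]-6-(propan-2-yl)octa-1,7-dien-3-ol (both C3 epimers)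
Conditions: CH2=CHMgBr, THF, −78 °C
Reagents that add atoms: vinylmagnesium bromide, C=C[Mg]Br
Why: Grignard 1,2-addition; the new carbinol centre need not be controlled because it is oxidised in step 9.

Step 8
Reactants: 9 (5R,6S)-5-[(tert-butyldimethylsilyl)oxy]-6-(propan-2-yl)octa-1,7-dien-3-ol
Product: 10 (4S,5R)-5-[(tert-butyldimethylsilyl)oxy]-4-(propan-2-yl)cyclohex-2-en-1-ol (both C1 epimers)
Conditions: second-generation Grubbs catalyst (H2IMes)(PCy3)Cl2Ru=CHPh (3 mol %), CH2Cl2, 40 °C
Reagents that add atoms: none
Why: ring-closing metathesis of two monosubstituted alkenes to an unstrained cyclohexene with loss of ethene; the stereocentres are not involved.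

Step 9
Reactants: 10 (4S,5R)-5-[(tert-butyldimethylsilyl)oxy]-4-(propan-2-yl)cyclohex-2-en-1-ol
Product: 11 (4S,5R)-5-[(tert-butyldimethylsilyl)oxy]-4-(propan-2-yl)cyclohex-2-en-1-one
Conditions: Dess–Martin periodinane, CH2Cl2, rt
Reagents that add atoms: none
Why: Dess–Martin oxidation of the allylic alcohol; no base is present, so the enone should not lose its δ-silyloxy group by dienolisation.

Step 10
Reactants: 11 (4S,5R)-5-[(tert-butyldimethylsilyl)oxy]-4-(propan-2-yl)cyclohex-2-en-1-one; 12 ethyl bromoacetate
Product: 14 ethyl 2-[(1R,2S,3S,4R)-4-[(tert-butyldimethylsilyl)oxy]-2-ethenyl-6-oxo-3-(propan-2-yl)cyclohexyl]acetate, via bromomagnesium enolate 13 (not isolated)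
Conditions: CH2=CHMgBr, CuBr·SMe2 (10 mol %), THF, −78 → −40 °C; then HMPA, 12, −78 → −20 °C
Reagents that add atoms: vinylmagnesium bromide, C=C[Mg]Br
Why: copper-catalysed conjugate addition followed by enolate alkylation (three-component coupling); the vinyl copper species should add anti to the isopropyl and silyloxy groups (sets C7a), and the regiodefined enolate should be alkylated anti to the new vinyl group (sets C3a), this product also being the thermodynamic one.

Step 11
Reactants: 14 ethyl 2-[(1R,2S,3S,4R)-4-[(tert-butyldimethylsilyl)oxy]-2-ethenyl-6-oxo-3-(propan-2-yl)cyclohexyl]acetate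
Product: 15 ethyl 2-[(1R,2R,3S,4R)-4-[(tert-butyldimethylsilyl)oxy]-2-ethenyl-6-methylidene-3-(propan-2-yl)cyclohexyl]acetate
Conditions: Ph3PCH3Br, KOtBu, THF, 0 °C → rt
Reagents that add atoms: methyltriphenylphosphonium bromide, C[P+](c1ccccc1)(c1ccccc1)c1ccccc1.[Br-]
Why: Wittig methylenation; the ketone reacts far faster than the ester, and removing the ketone now takes it out of reach of the Grignard reagents and ends the risk of β-elimination of the C6 silyloxy group.

Step 12
Reactants: 15 ethyl 2-[(1R,2R,3S,4R)-4-[(tert-butyldimethylsilyl)oxy]-2-ethenyl-6-methylidene-3-(propan-2-yl)cyclohexyl]acetate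
Product: 16 2-[(1R,2R,3S,4R)-4-[(tert-butyldimethylsilyl)oxy]-2-ethenyl-6-methylidene-3-(propan-2-yl)cyclohexyl]-N-methoxy-N-methylacetamide
Conditions: MeNH(OMe)·HCl, iPrMgCl, THF, −20 → 0 °C
Reagents that add atoms: N,O-dimethylhydroxylamine hydrochloride, CNOC.Cl
Why: Weinreb amide formation by aminolysis of the ester with the chloromagnesium amide; the alkenes and the silyl ether are inert.

Step 13
Reactants: 16 2-[(1R,2R,3S,4R)-4-[(tert-butyldimethylsilyl)oxy]-2-ethenyl-6-methylidene-3-(propan-2-yl)cyclohexyl]-N-methoxy-N-methylacetamide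
Product: 17 1-[(1R,2R,3S,4R)-4-[(tert-butyldimethylsilyl)oxy]-2-ethenyl-6-methylidene-3-(propan-2-yl)cyclohexyl]-3-methylbut-3-en-2-one
Conditions: CH2=C(CH3)MgBr, THF, −20 → 0 °C; cold aq. NH4Cl
Reagents that add atoms: isopropenylmagnesium bromide, CC(=C)[Mg]Br
Why: Weinreb ketone synthesis; the chelated tetrahedral adduct should survive until the cold quench, so that a single isopropenyl group is introduced.

Step 14
Reactants: 17 1-[(1R,2R,3S,4R)-4-[(tert-butyldimethylsilyl)oxy]-2-ethenyl-6-methylidene-3-(propan-2-yl)cyclohexyl]-3-methylbut-3-en-2-one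
Product: 18 (4aR,7R,8S,8aR)-7-[(tert-butyldimethylsilyl)oxy]-2-methyl-5-methylidene-8-(propan-2-yl)-4a,5,6,7,8,8a-hexahydronaphthalen-3(4H)-one
Conditions: second-generation Hoveyda–Grubbs catalyst (H2IMes)Cl2Ru(=CH–C6H4-2-OiPr) (5 mol %), toluene, 80 °C
Reagents that add atoms: none
Why: ring-closing metathesis between the vinyl group and the isopropenyl ketone gives the six-membered 2-methyl enone; the ring methylidene is 1,1-disubstituted and hindered and could only close a four- or five-membered ring, so it should stay out.

Step 15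
Reactants: 18 (4aR,7R,8S,8aR)-7-[(tert-butyldimethylsilyl)oxy]-2-methyl-5-methylidene-8-(propan-2-yl)-4a,5,6,7,8,8a-hexahydronaphthalen-3(4H)-one
Product: 19 (3S,4aR,7R,8S,8aR)-7-[(tert-butyldimethylsilyl)oxy]-2-methyl-5-methylidene-8-(propan-2-yl)-3,4,4a,5,6,7,8,8a-octahydronaphthalen-3-ol
Conditions: NaBH4, CeCl3·7H2O, MeOH, −78 → −40 °C
Reagents that add atoms: none
Why: Luche reduction; axial hydride delivery from the β face of the rigid trans-fused enone should give the α (pseudo-equatorial) allylic alcohol, which sets C3.

Step 16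
Reactants: 19 (3S,4aR,7R,8S,8aR)-7-[(tert-butyldimethylsilyl)oxy]-2-methyl-5-methylidene-8-(propan-2-yl)-3,4,4a,5,6,7,8,8a-octahydronaphthalen-3-ol
Product: 21 (1R,2S,3S,4aR,7R,8S,8aR)-7-[(tert-butyldimethylsilyl)oxy]-2-methyl-5-methylidene-8-(propan-2-yl)decahydronaphthalene-1,2,3-triol, via hexavalent osmium glycolate TMEDA chelate 20 (not isolated)
Conditions: OsO4 (1.0 equiv), TMEDA (1.1 equiv), CH2Cl2, −78 °C; then aq. Na2SO3, THF, 60 °C
Reagents that add atoms: osmium tetroxide, O=[Os](=O)(=O)=O
Why: hydrogen-bond-directed dihydroxylation with OsO4·TMEDA; the allylic hydroxyl binds the diamine-ligated oxidant and delivers it syn (α face), which sets C1 and C2 all-cis to C3; the same hydrogen bond should favour the ring B alkene over the undirected, hindered methylidene.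

Step 17
Reactants: 21 (1R,2S,3S,4aR,7R,8S,8aR)-7-[(tert-butyldimethylsilyl)oxy]-2-methyl-5-methylidene-8-(propan-2-yl)decahydronaphthalene-1,2,3-triol
Product: 22 (1R,2R,3S,4aR,7R,8S,8aR)-7-[(tert-butyldimethylsilyl)oxy]-2-methyl-5-methylidene-8-(propan-2-yl)-3-[(triethylsilyl)oxy]decahydronaphthalene-1,2-diol
Conditions: Et3SiCl (1.05 equiv), imidazole, CH2Cl2, −40 → −20 °C
Reagents that add atoms: chlorotriethylsilane, CC[Si](Cl)(CC)CC
Why: selective silylation; the C3 hydroxyl has a CH2 neighbour, whereas the C1 hydroxyl is wedged between the ring fusion, the quaternary carbinol and the peri isopropyl group, and the tertiary hydroxyl is inert.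

Step 18
Reactants: 22 (1R,2R,3S,4aR,7R,8S,8aR)-7-[(tert-butyldimethylsilyl)oxy]-2-methyl-5-methylidene-8-(propan-2-yl)-3-[(triethylsilyl)oxy]decahydronaphthalene-1,2-diol
Product: 23 (1R,2S,3S,4aR,7R,8S,8aR)-7-[(tert-butyldimethylsilyl)oxy]-2-hydroxy-2-methyl-5-methylidene-8-(propan-2-yl)-3-[(triethylsilyl)oxy]decahydronaphthalen-1-yl methanesulfonate
Conditions: MsCl, Et3N, CH2Cl2, −20 → 0 °C
Reagents that add atoms: methanesulfonyl chloride, CS(Cl)(=O)=O
Why: mesylation through sulfene, a small electrophile that should reach the hindered secondary hydroxyl while the tertiary hydroxyl stays free; the configuration at C1 is retained.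

Step 19
Reactants: 23 (1R,2S,3S,4aR,7R,8S,8aR)-7-[(tert-butyldimethylsilyl)oxy]-2-hydroxy-2-methyl-5-methylidene-8-(propan-2-yl)-3-[(triethylsilyl)oxy]decahydronaphthalen-1-yl methanesulfonate
Product: 25 1-[(1R,2S,3aR,6R,7S,7aR)-6-[(tert-butyldimethylsilyl)oxy]-4-methylidene-7-(propan-2-yl)-2-[(triethylsilyl)oxy]octahydro-1H-inden-1-yl]ethan-1-one, via diethylaluminium alkoxide 24 (not isolated)
Conditions: Et3Al (3 equiv), CH2Cl2, −78 → −20 °C
Reagents that add atoms: none
Why: Et3Al turns the tertiary hydroxyl into an aluminium alkoxide (ethane is lost) and the Lewis-acidic aluminium also binds a sulfonyl oxygen; as the C1–O bond lengthens, the C2–C3 ring bond, antiperiplanar to it, moves from C2 to C1 while the oxygen lone pair closes the C=O bond, so C2 becomes the acetyl carbonyl and C3 becomes hydrindane C2. The closest known reaction type is the organoaluminium-promoted semipinacol (pinacol-type) rearrangement of 2-hydroxy sulfonates, used for contracting decalin diol monosulfonates to acyl hydrindanes. The five-membered ring arises by a 1,2-shift, so it is a ring contraction and not an exo or endo cyclisation, and no Baldwin mode applies. The one new stereocentre, hydrindane C1, is formed with inversion and is therefore controlled by the α-equatorial C1–O bond of 23; the migrating carbon keeps its configuration and the trans fusion is passed on unchanged. The step needs ring-bond migration and not methyl or hydride migration: in the rigid trans-decalin the equatorial sulfonate is antiperiplanar only to the C2–C3 ring bond, the methyl and hydroxyl on C2 are gauche to it, and H-8a is not anti, so elimination has no path. The oxygen on C2 is cis to the leaving group, so epoxide closure is also excluded. Departure should be helped by relief of the peri strain between the sulfonate and the isopropyl group, which offsets the lower migratory aptitude of the silyloxy-bearing carbon. The non-basic aluminium conditions and low temperature are chosen to spare the new β-silyloxy ketone from elimination, to prevent silyl transfer to the alkoxide and to avoid ethyl addition to the ketone.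

Step 20
Reactants: 25 1-[(1R,2S,3aR,6R,7S,7aR)-6-[(tert-butyldimethylsilyl)oxy]-4-methylidene-7-(propan-2-yl)-2-[(triethylsilyl)oxy]octahydro-1H-inden-1-yl]ethan-1-one
Product: 26 1-[(1R,2S,3aR,6R,7S,7aR)-6-[(tert-butyldimethylsilyl)oxy]-2-hydroxy-4-methylidene-7-(propan-2-yl)octahydro-1H-inden-1-yl]ethan-1-one
Conditions: PPTS, MeOH/CH2Cl2, 0 °C
Reagents that add atoms: none
Why: selective acid methanolysis of the triethylsilyl ether; the hindered axial tert-butyldimethylsilyl ether should survive, and mild acid avoids enolisation of the β-hydroxy ketone.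

Step 21
Reactants: 26 1-[(1R,2S,3aR,6R,7S,7aR)-6-[(tert-butyldimethylsilyl)oxy]-2-hydroxy-4-methylidene-7-(propan-2-yl)octahydro-1H-inden-1-yl]ethan-1-one; 27 angelic acid
Product: 29 (1R,2S,3aR,6R,7S,7aR)-1-acetyl-6-[(tert-butyldimethylsilyl)oxy]-4-methylidene-7-(propan-2-yl)octahydro-1H-inden-2-yl (2Z)-2-methylbut-2-enoate, via angelic 2,4,6-trichlorobenzoic anhydride 28 (not isolated)
Conditions: 27, 2,4,6-Cl3C6H2COCl, Et3N, toluene, rt; then 26, 80 °C (no DMAP)
Reagents that add atoms: none
Why: Yamaguchi-type mixed-anhydride esterification run thermally without a nucleophilic catalyst, the variant suited to angelates because it avoids the conjugate addition–elimination that converts the Z acyl group into the tiglate; the C2 configuration is retained.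

Step 22
Reactants: 29 (1R,2S,3aR,6R,7S,7aR)-1-acetyl-6-[(tert-butyldimethylsilyl)oxy]-4-methylidene-7-(propan-2-yl)octahydro-1H-inden-2-yl (2Z)-2-methylbut-2-enoate
Product: 30 (1R,2S,3aR,6R,7S,7aR)-1-acetyl-6-hydroxy-4-methylidene-7-(propan-2-yl)octahydro-1H-inden-2-yl (2Z)-2-methylbut-2-enoate
Conditions: HF·pyridine, pyridine, THF, 0 °C → rt
Reagents that add atoms: none
Why: fluoride-mediated desilylation under weakly acidic conditions, which should leave the β-acyloxy ketone, the angelate and the exocyclic alkene intact.

Step 23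
Reactants: 27 angelic acid
Product: 31 (2Z)-2-methylbut-2-en-1-ol
Conditions: LiAlH4, Et2O, 0 °C
Reagents that add atoms: none
Why: hydride reduction of the carboxylic acid; the alkyl-substituted alkene is not reduced and its Z geometry should be kept.

Step 24
Reactants: 31 (2Z)-2-methylbut-2-en-1-ol
Product: 32 [(2R,3S)-2,3-dimethyloxiran-2-yl]methanol
Conditions: Ti(OiPr)4 (10 mol %), D-(−)-diethyl tartrate (12 mol %), tBuOOH, 4 Å MS, CH2Cl2, −20 °C
Reagents that add atoms: tert-butyl hydroperoxide, CC(C)(C)OO
Why: Sharpless asymmetric epoxidation; L-(+)-tartrate gives 2S epoxy alcohols from allylic alcohols of this substitution pattern, so the D-(−)-tartrate should deliver oxygen to the opposite face and give 2R,3S; the syn addition carries over the Z geometry, so the hydroxymethyl group and the C3 methyl group stay cis and the two methyl groups stay trans.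

Step 25
Reactants: 32 [(2R,3S)-2,3-dimethyloxiran-2-yl]methanol
Product: 33 (2S,3S)-2,3-dimethyloxirane-2-carboxylic acid
Conditions: RuCl3·xH2O (2 mol %), NaIO4, MeCN/EtOAc/H2O, 0 °C → rt
Reagents that add atoms: sodium periodate, [Na+].[O-]I(=O)(=O)=O; water, O
Why: RuO4-catalysed oxidation of a primary epoxy alcohol to the glycidic acid; the stereocentres are untouched and the descriptor at C2 changes only because the substituent ranking changes.

Step 26
Reactants: 30 (1R,2S,3aR,6R,7S,7aR)-1-acetyl-6-hydroxy-4-methylidene-7-(propan-2-yl)octahydro-1H-inden-2-yl (2Z)-2-methylbut-2-enoate; 33 (2S,3S)-2,3-dimethyloxirane-2-carboxylic acid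
Product: 35 (1R,2S,3aR,6R,7S,7aR)-1-acetyl-4-methylidene-2-{[(2Z)-2-methylbut-2-enoyl]oxy}-7-(propan-2-yl)octahydro-1H-inden-6-yl (2S,3S)-2,3-dimethyloxirane-2-carboxylate, via mixed 2,4,6-trichlorobenzoic anhydride 34 (not isolated)
Conditions: 33, 2,4,6-Cl3C6H2COCl, Et3N, toluene, 0 °C → rt; then 30, DMAP, rt → 40 °C
Reagents that add atoms: none
Why: Yamaguchi esterification; the acylpyridinium derived from the mixed anhydride should be reactive enough for the hindered axial C6 hydroxyl, the acid has no α-hydrogen to epimerise, and C6 keeps its configuration.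

## Compound list

1 | (2E)-4-methylpent-2-enal | CC(C)/C=C/C=O | starting material
2 | (2E)-4-methylpent-2-en-1-ol | CC(C)/C=C/CO | intermediate
3 | 2-[(2E)-4-methylpent-2-en-1-yl]-4,4,5,5-tetramethyl-1,3,2-dioxaborolane | CC(C)/C=C/CB1OC(C)(C)C(C)(C)O1 | intermediate
4 | 3-[(tert-butyldimethylsilyl)oxy]propanal | CC(C)(C)[Si](C)(C)OCCC=O | starting material
5 | (3R,4S)-1-[(tert-butyldimethylsilyl)oxy]-4-(propan-2-yl)hex-5-en-3-ol | CC(C)(C)[Si](C)(C)OCC[C@@H](O)[C@@H](C(C)C)C=C | intermediate
6 | (3R,4S)-1,3-bis[(tert-butyldimethylsilyl)oxy]-4-(propan-2-yl)hex-5-ene | CC(C)(C)[Si](C)(C)OCC[C@@H](O[Si](C)(C)C(C)(C)C)[C@@H](C(C)C)C=C | intermediate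
7 | (3R,4S)-3-[(tert-butyldimethylsilyl)oxy]-4-(propan-2-yl)hex-5-en-1-ol | OCC[C@@H](O[Si](C)(C)C(C)(C)C)[C@@H](C(C)C)C=C | intermediate
8 | (3R,4S)-3-[(tert-butyldimethylsilyl)oxy]-4-(propan-2-yl)hex-5-enal | O=CC[C@@H](O[Si](C)(C)C(C)(C)C)[C@@H](C(C)C)C=C | intermediate
9 | (5R,6S)-5-[(tert-butyldimethylsilyl)oxy]-6-(propan-2-yl)octa-1,7-dien-3-ol, both C3 epimers | C=CC(O)C[C@@H](O[Si](C)(C)C(C)(C)C)[C@@H](C(C)C)C=C | intermediate
10 | (4S,5R)-5-[(tert-butyldimethylsilyl)oxy]-4-(propan-2-yl)cyclohex-2-en-1-ol, both C1 epimers | OC1C[C@@H](O[Si](C)(C)C(C)(C)C)[C@@H](C(C)C)C=C1 | intermediate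
11 | (4S,5R)-5-[(tert-butyldimethylsilyl)oxy]-4-(propan-2-yl)cyclohex-2-en-1-one | O=C1C[C@@H](O[Si](C)(C)C(C)(C)C)[C@@H](C(C)C)C=C1 | intermediate
12 | ethyl bromoacetate | CCOC(=O)CBr | starting material
13 | bromomagnesium enolate of the 3-vinyl ketone (not isolated) | C1[C@@H](O[Si](C)(C)C(C)(C)C)[C@@H](C(C)C)[C@H](C=C)C=C1O[Mg]Br | intermediate
14 | ethyl 2-[(1R,2S,3S,4R)-4-[(tert-butyldimethylsilyl)oxy]-2-ethenyl-6-oxo-3-(propan-2-yl)cyclohexyl]acetate | O=C1C[C@@H](O[Si](C)(C)C(C)(C)C)[C@@H](C(C)C)[C@H](C=C)[C@H]1CC(=O)OCC | intermediate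
15 | ethyl 2-[(1R,2R,3S,4R)-4-[(tert-butyldimethylsilyl)oxy]-2-ethenyl-6-methylidene-3-(propan-2-yl)cyclohexyl]acetate | C=C1C[C@@H](O[Si](C)(C)C(C)(C)C)[C@@H](C(C)C)[C@H](C=C)[C@H]1CC(=O)OCC | intermediate
16 | 2-[(1R,2R,3S,4R)-4-[(tert-butyldimethylsilyl)oxy]-2-ethenyl-6-methylidene-3-(propan-2-yl)cyclohexyl]-N-methoxy-N-methylacetamide | C=C1C[C@@H](O[Si](C)(C)C(C)(C)C)[C@@H](C(C)C)[C@H](C=C)[C@H]1CC(=O)N(C)OC | intermediate
17 | 1-[(1R,2R,3S,4R)-4-[(tert-butyldimethylsilyl)oxy]-2-ethenyl-6-methylidene-3-(propan-2-yl)cyclohexyl]-3-methylbut-3-en-2-one | C=C1C[C@@H](O[Si](C)(C)C(C)(C)C)[C@@H](C(C)C)[C@H](C=C)[C@H]1CC(=O)C(C)=C | intermediate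
18 | (4aR,7R,8S,8aR)-7-[(tert-butyldimethylsilyl)oxy]-2-methyl-5-methylidene-8-(propan-2-yl)-4a,5,6,7,8,8a-hexahydronaphthalen-3(4H)-one (locants as in 23) | C=C1C[C@@H](O[Si](C)(C)C(C)(C)C)[C@@H](C(C)C)[C@@H]2C=C(C)C(=O)C[C@@H]12 | intermediate
19 | (3S,4aR,7R,8S,8aR)-7-[(tert-butyldimethylsilyl)oxy]-2-methyl-5-methylidene-8-(propan-2-yl)-3,4,4a,5,6,7,8,8a-octahydronaphthalen-3-ol (locants as in 23) | C=C1C[C@@H](O[Si](C)(C)C(C)(C)C)[C@@H](C(C)C)[C@@H]2C=C(C)[C@@H](O)C[C@@H]12 | intermediate
20 | C1,C2 glycolate of hexavalent osmium with chelating TMEDA (not isolated) | C=C1C[C@@H](O[Si](C)(C)C(C)(C)C)[C@@H](C(C)C)[C@@H]2[C@H]3O[Os-2]4(=O)(=O)(O[C@@]3(C)[C@@H](O)C[C@@H]12)[N+](C)(C)CC[N+]4(C)C | intermediate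
21 | (1R,2S,3S,4aR,7R,8S,8aR)-7-[(tert-butyldimethylsilyl)oxy]-2-methyl-5-methylidene-8-(propan-2-yl)decahydronaphthalene-1,2,3-triol | C=C1C[C@@H](O[Si](C)(C)C(C)(C)C)[C@@H](C(C)C)[C@@H]2[C@@H](O)[C@@](C)(O)[C@@H](O)C[C@@H]12 | intermediate
22 | (1R,2R,3S,4aR,7R,8S,8aR)-7-[(tert-butyldimethylsilyl)oxy]-2-methyl-5-methylidene-8-(propan-2-yl)-3-[(triethylsilyl)oxy]decahydronaphthalene-1,2-diol | C=C1C[C@@H](O[Si](C)(C)C(C)(C)C)[C@@H](C(C)C)[C@@H]2[C@@H](O)[C@@](C)(O)[C@@H](O[Si](CC)(CC)CC)C[C@@H]12 | intermediate
23 | (1R,2S,3S,4aR,7R,8S,8aR)-7-[(tert-butyldimethylsilyl)oxy]-2-hydroxy-2-methyl-5-methylidene-8-(propan-2-yl)-3-[(triethylsilyl)oxy]decahydronaphthalen-1-yl methanesulfonate (cadinane-type hydroxy mesylate) | C=C1C[C@@H](O[Si](C)(C)C(C)(C)C)[C@@H](C(C)C)[C@@H]2[C@@H](OS(C)(=O)=O)[C@@](C)(O)[C@@H](O[Si](CC)(CC)CC)C[C@@H]12 | intermediate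
24 | diethylaluminium alkoxide of 23 (not isolated) | C=C1C[C@@H](O[Si](C)(C)C(C)(C)C)[C@@H](C(C)C)[C@@H]2[C@@H](OS(C)(=O)=O)[C@@](C)(O[Al](CC)CC)[C@@H](O[Si](CC)(CC)CC)C[C@@H]12 | intermediate
25 | 1-[(1R,2S,3aR,6R,7S,7aR)-6-[(tert-butyldimethylsilyl)oxy]-4-methylidene-7-(propan-2-yl)-2-[(triethylsilyl)oxy]octahydro-1H-inden-1-yl]ethan-1-one (oplopane core) | C=C1C[C@@H](O[Si](C)(C)C(C)(C)C)[C@@H](C(C)C)[C@@H]2[C@@H](C(C)=O)[C@@H](O[Si](CC)(CC)CC)C[C@@H]12 | intermediate
26 | 1-[(1R,2S,3aR,6R,7S,7aR)-6-[(tert-butyldimethylsilyl)oxy]-2-hydroxy-4-methylidene-7-(propan-2-yl)octahydro-1H-inden-1-yl]ethan-1-one | C=C1C[C@@H](O[Si](C)(C)C(C)(C)C)[C@@H](C(C)C)[C@@H]2[C@@H](C(C)=O)[C@@H](O)C[C@@H]12 | intermediate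
27 | angelic acid, (2Z)-2-methylbut-2-enoic acid | C/C=C(/C)C(=O)O | starting material
28 | (2Z)-2-methylbut-2-enoic 2,4,6-trichlorobenzoic anhydride (not isolated) | C/C=C(/C)C(=O)OC(=O)c1c(Cl)cc(Cl)cc1Cl | intermediate
29 | (1R,2S,3aR,6R,7S,7aR)-1-acetyl-6-[(tert-butyldimethylsilyl)oxy]-4-methylidene-7-(propan-2-yl)octahydro-1H-inden-2-yl (2Z)-2-methylbut-2-enoate | C=C1C[C@@H](O[Si](C)(C)C(C)(C)C)[C@@H](C(C)C)[C@@H]2[C@@H](C(C)=O)[C@@H](OC(=O)/C(C)=C\C)C[C@@H]12 | intermediate
30 | (1R,2S,3aR,6R,7S,7aR)-1-acetyl-6-hydroxy-4-methylidene-7-(propan-2-yl)octahydro-1H-inden-2-yl (2Z)-2-methylbut-2-enoate | C=C1C[C@@H](O)[C@@H](C(C)C)[C@@H]2[C@@H](C(C)=O)[C@@H](OC(=O)/C(C)=C\C)C[C@@H]12 | intermediate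
31 | (2Z)-2-methylbut-2-en-1-ol | C/C=C(/C)CO | intermediate
32 | [(2R,3S)-2,3-dimethyloxiran-2-yl]methanol | OC[C@@]1(C)O[C@H]1C | intermediate
33 | (2S,3S)-2,3-dimethyloxirane-2-carboxylic acid | OC(=O)[C@@]1(C)O[C@H]1C | intermediate
34 | (2S,3S)-2,3-dimethyloxirane-2-carboxylic 2,4,6-trichlorobenzoic anhydride (not isolated) | O=C(OC(=O)[C@@]1(C)O[C@H]1C)c1c(Cl)cc(Cl)cc1Cl | intermediate
35 | (1R,2S,3aR,6R,7S,7aR)-1-acetyl-4-methylidene-2-{[(2Z)-2-methylbut-2-enoyl]oxy}-7-(propan-2-yl)octahydro-1H-inden-6-yl (2S,3S)-2,3-dimethyloxirane-2-carboxylate (CNP0300602.1) | C=C1C[C@@H](OC(=O)[C@@]2(C)O[C@H]2C)[C@@H](C(C)C)[C@@H]2[C@@H](C(C)=O)[C@@H](OC(=O)/C(C)=C\C)C[C@@H]12 | target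

## Step count and least certain steps

Total step count: 26. Longest linear sequence: 23 steps (steps 1–22 and 26); the epoxy acid branch (steps 23–25) joins at step 26.

**Step 19 (key step).** The most likely failure is slow ionisation of the hindered sulfonate, because the migrating carbon carries an oxygen. If the mixture then has to be warmed, the new β-silyloxy ketone may lose its silyloxy group, or ethyl may be transferred from aluminium to the ketone. The fallback sets out from diol 22 and returns at 25. Treating 22 with triflic anhydride and 2,6-di-tert-butyl-4-methylpyridine in CH2Cl2 at −78 → −20 °C should give the secondary hydroxy triflate F1, which is not isolated. Its far better leaving group should let the same ring-bond shift proceed with only the free tertiary hydroxyl as the push, without Lewis acid or alkoxide, as in triflate-triggered ring contractions of cyclic diols.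

**Step 16.** The likely failure is loss of chemoselectivity, with competing osmylation of the exocyclic methylidene, or incomplete syn delivery on the face that also carries the axial silyloxy group of ring A. The fallback sets out from 14 and returns at 21, and moves the methylenation behind the dihydroxylation. Keto ester 14 is ketalised (1,2-bis(trimethylsilyloxy)ethane, catalytic TMSOTf, CH2Cl2, −78 °C) to dioxolane F2. Under the conditions of steps 12 to 15, F2 should then give in turn Weinreb amide F3, isopropenyl ketone F4, bicyclic enone F5 and allylic alcohol F6. In F6 the ring B alkene is the only alkene, so the dihydroxylation of step 16 should pass through osmate F7 (not isolated) to ketal triol F8. Aqueous acetic acid in THF should then free keto triol F9, and excess Ph3P=CH2 in THF should convert F9 into 21.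

**Step 10.** The likely failure is slow alkylation of the magnesium enolate. Proton exchange with the product would then move the enolate to the C5 side, and the axial silyloxy group at C6 would be eliminated. The fallback sets out from 11 and returns at 14. The copper-catalysed vinyl addition is run with Me3SiCl so that the regiodefined silyl enol ether F10 is isolated. MeLi in THF at 0 °C then frees the lithium enolate F11 (not isolated), which is alkylated at once with 12 in THF/HMPA at −78 °C.

**Step 21.** The likely failures are Z to E drift of the activated acyl group and amine-induced β-elimination at the β-oxy ketone during the heated acylation. The fallback sets out from 26 and 27 and returns at 29. Angelic acid is dehydrated with N,N′-dicyclohexylcarbodiimide to the symmetric anhydride F12. This acylates 26 under Lewis acid catalysis (catalytic Sc(OTf)3, MeCN, −20 °C), a base-free acyl transfer that has no amine to add to the double bond or to deprotonate C1.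

**Step 26.** The likely failure is slow acylation of the hindered axial C6 hydroxyl, with prolonged exposure of the β-angeloyloxy ketone to DMAP and Et3N and loss of angelic acid by elimination. The fallback sets out from 25 and returns at 35, and reverses the order of the two esterifications so that the forcing acylation meets the less elimination-prone β-silyloxy ketone. Both silyl groups of 25 are removed with HF·pyridine in THF to give diol F13. The less hindered C2 hydroxyl is silylated again (Et3SiCl, imidazole, CH2Cl2, −40 °C) to give silyl ether F14. The C6 hydroxyl of F14 is esterified with 33 through 34 under the conditions of step 26 to give epoxy ester F15. PPTS in MeOH at 0 °C should then cleave the triethylsilyl ether to give hydroxy ester F16, and F16 is acylated with 28 under the conditions of step 21 to give 35.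

## Further compounds

F1 | step 19 | (1R,2S,3S,4aR,7R,8S,8aR)-7-[(tert-butyldimethylsilyl)oxy]-2-hydroxy-2-methyl-5-methylidene-8-(propan-2-yl)-3-[(triethylsilyl)oxy]decahydronaphthalen-1-yl trifluoromethanesulfonate (not isolated) | C=C1C[C@@H](O[Si](C)(C)C(C)(C)C)[C@@H](C(C)C)[C@@H]2[C@@H](OS(=O)(=O)C(F)(F)F)[C@@](C)(O)[C@@H](O[Si](CC)(CC)CC)C[C@@H]12
F2 | step 16 | ethylene ketal of keto ester 14 | C12(OCCO1)C[C@@H](O[Si](C)(C)C(C)(C)C)[C@@H](C(C)C)[C@H](C=C)[C@H]2CC(=O)OCC
F3 | step 16 | N-methoxy-N-methylamide of F2 | C12(OCCO1)C[C@@H](O[Si](C)(C)C(C)(C)C)[C@@H](C(C)C)[C@H](C=C)[C@H]2CC(=O)N(C)OC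
F4 | step 16 | isopropenyl ketone from F3 | C12(OCCO1)C[C@@H](O[Si](C)(C)C(C)(C)C)[C@@H](C(C)C)[C@H](C=C)[C@H]2CC(=O)C(C)=C
F5 | step 16 | C5 ethylene ketal analogue of bicyclic enone 18 | C13(OCCO3)C[C@@H](O[Si](C)(C)C(C)(C)C)[C@@H](C(C)C)[C@@H]2C=C(C)C(=O)C[C@@H]12
F6 | step 16 | C5 ethylene ketal analogue of allylic alcohol 19 | C13(OCCO3)C[C@@H](O[Si](C)(C)C(C)(C)C)[C@@H](C(C)C)[C@@H]2C=C(C)[C@@H](O)C[C@@H]12
F7 | step 16 | C5 ethylene ketal analogue of osmate 20 (not isolated) | C13(OCCO3)C[C@@H](O[Si](C)(C)C(C)(C)C)[C@@H](C(C)C)[C@@H]2[C@H]3O[Os-2]4(=O)(=O)(O[C@@]3(C)[C@@H](O)C[C@@H]12)[N+](C)(C)CC[N+]4(C)C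
F8 | step 16 | C5 ethylene ketal analogue of triol 21 | C13(OCCO3)C[C@@H](O[Si](C)(C)C(C)(C)C)[C@@H](C(C)C)[C@@H]2[C@@H](O)[C@@](C)(O)[C@@H](O)C[C@@H]12
F9 | step 16 | C5 ketone analogue of triol 21 (keto triol) | O=C1C[C@@H](O[Si](C)(C)C(C)(C)C)[C@@H](C(C)C)[C@@H]2[C@@H](O)[C@@](C)(O)[C@@H](O)C[C@@H]12
F10 | step 10 | trimethylsilyl enol ether of the 3-vinyl ketone | C1[C@@H](O[Si](C)(C)C(C)(C)C)[C@@H](C(C)C)[C@H](C=C)C=C1O[Si](C)(C)C
F11 | step 10 | lithium enolate of the 3-vinyl ketone (not isolated) | C1[C@@H](O[Si](C)(C)C(C)(C)C)[C@@H](C(C)C)[C@H](C=C)C=C1O[Li]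
F12 | step 21 | (2Z)-2-methylbut-2-enoic anhydride (angelic anhydride) | C/C=C(/C)C(=O)OC(=O)/C(C)=C\C
F13 | step 26 | 1-[(1R,2S,3aR,6R,7S,7aR)-2,6-dihydroxy-4-methylidene-7-(propan-2-yl)octahydro-1H-inden-1-yl]ethan-1-one | C=C1C[C@@H](O)[C@@H](C(C)C)[C@@H]2[C@@H](C(C)=O)[C@@H](O)C[C@@H]12
F14 | step 26 | C2 triethylsilyl ether of F13 with free C6 hydroxyl | C=C1C[C@@H](O)[C@@H](C(C)C)[C@@H]2[C@@H](C(C)=O)[C@@H](O[Si](CC)(CC)CC)C[C@@H]12
F15 | step 26 | C6 (2S,3S)-2,3-dimethyloxirane-2-carboxylate of F14 | C=C1C[C@@H](OC(=O)[C@@]2(C)O[C@H]2C)[C@@H](C(C)C)[C@@H]2[C@@H](C(C)=O)[C@@H](O[Si](CC)(CC)CC)C[C@@H]12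
F16 | step 26 | C6 (2S,3S)-2,3-dimethyloxirane-2-carboxylate with free C2 hydroxyl | C=C1C[C@@H](OC(=O)[C@@]2(C)O[C@H]2C)[C@@H](C(C)C)[C@@H]2[C@@H](C(C)=O)[C@@H](O)C[C@@H]12
A1 | alternative 1 | (3E,5S)-5-{[(tert-butyldimethylsilyl)oxy]methyl}-6-methylhept-3-en-2-one | CC(C)(C)[Si](C)(C)OC[C@@H](C(C)C)/C=C/C(C)=O
A2 | alternative 1 | pent-3-yn-2-one | CC#CC(C)=O
A3 | alternative 1 | trans-4,5-disubstituted 1-acetylcyclopentene (4-acetyl, 5-[1-(silyloxy)-3-methylbutan-2-yl]) | CC(C)(C)[Si](C)(C)OC[C@@H](C(C)C)[C@@H]1C(C(C)=O)=CC[C@H]1C(C)=O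
A4 | alternative 2 | C3a–C4 fused trimethylsiloxycyclopropane bearing the C1 dioxolane and the C2 aldehyde | O=C[C@H](C1(C)OCCO1)[C@H]1[C@H](C(C)C)[C@H](O[Si](C)(C)C(C)(C)C)C[C@]2(O[Si](C)(C)C)C[C@H]12
A5 | alternative 2 | trans-hydrindan-4-one with C2 carbinol and C1 2-methyl-1,3-dioxolan-2-yl group | O=C1C[C@@H](O[Si](C)(C)C(C)(C)C)[C@@H](C(C)C)[C@@H]2[C@@H](C3(C)OCCO3)[C@@H](O)C[C@@H]12
A6 | alternative 3 | α-diazo trans-decalone with C4 ethylene ketal | O=C1C(=[N+]=[N-])[C@@H](O[Si](CC)(CC)CC)C[C@@H]2[C@@H]1[C@H](C(C)C)[C@H](O[Si](C)(C)C(C)(C)C)CC23OCCO3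
A7 | alternative 3 | trans-hydrindane C1 N-methoxy-N-methylcarboxamide | CON(C)C(=O)[C@H]1[C@@H](O[Si](CC)(CC)CC)C[C@@H]2[C@@H]1[C@H](C(C)C)[C@H](O[Si](C)(C)C(C)(C)C)CC23OCCO3
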